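The runs are calculated on assumed constants; noise was put on by code.

A small charge of Q is the first thing to reckon in teal and red: the step E + Q -> L takes one E for each Q, and we count everything in fractions of the E charge.

| flask | E | Z | Q | remark | time |
|---|---|---|---|---|---|
| cedar | 0.050 M | 1.3 equiv | 0.030 M | run made earlier |  |
| teal | 0.050 M | 1.30 equiv | 0.0150 M |  | 6.0 h |
| red | 0.050 M | 1.30 equiv | 0.0150 M |  | 12 h |

cedar run (percent of the E charged)

| time / min | J / % | E / % |
|---|---|---|
| 6.00 | 0.5 | 76.6 |
| 10.0 | 0.2 | 72.2 |
| 15.0 | 0 | 69.4 |
| 25.0 | 0.4 | 66.9 |
| 40.0 | 0.9 | 63.4 |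
| 80.0 | 2.2 | 56.3 |

(standard deviation of a reading: 0.5 percentage points)

- which of these there is most of at the end, counted by the E in it, teal (J / E)
- which of these there is most of at the end, counted by the E in it, red (J / E)
- amount of the one of these that there is most of at the end, in percent of the E charged, teal
- amount of the one of these that there is most of at the end, in percent of the E charged, red

We set two amounts against each other, the Q charged and the E charged:

Q charged / E charged = 30.0%

This ratio is the Q ceiling, the fraction of the E charge that becomes L if every Q is used. Z sets no such ceiling, since its 1.30 equiv exceeds the E charge, which makes E the limiting reagent for J. X sets none either, as E <-> X can hand its E back.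

At its last reading the cedar run had 41.5% of the charge outside E and J, below its own ceiling of 60.0%. That gap holds X as well as L. The ceiling in teal and red lies under it, and from the far end, with X counted, we reckon:

E + X + J ≥ 1 − ceiling = 70.0%

That remainder starts as E and can end as J, and the question is how far the hand-over has gone.

The forecast gives E at 42% (32% to 53%) in teal and J at 48% (34% to 66%) in red, saying “J is the likelier leader, but this is uncertain”.

Teal ends with E at 41.1%, and red with J at 47.6%: the leaders the forecast named, inside its ranges. In red at 12.0 h, L stands at 27.6%, under the ceiling of 30.0%, with 8.0% of the Q left.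

    E + Z → J + D (k = 0.310 M⁻¹ h⁻¹)
    E ⇌ X (K = 0.360, k = 3.90 h⁻¹)
    E + Q → L (k = 10.0 M⁻¹ h⁻¹)
    E + Z + D → J + 2 D (k = 190 M⁻² h⁻¹)

A neighbour of red with 0.013 M of E has a ceiling of 115%, above its whole E charge, so in that flask the ceiling gives no lower bound on E, X and J. That flask ends with L at 58.2%, E at 28.4% and J at 3.14%.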